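**Plan**

1. Numbering is lignan style: C7/C7' are the benzylic carbinols, C8/C8' the ring methines, C9/C9' the ring OCH2 groups. The target is the C2-symmetric (7S,8R,8'R,7'S) isomer.
2. Feature used: ring carbon C8 of the tetrahydrofuran carries the exocyclic carbon C7 at acyl level. The five-membered ring is therefore the contracted form of a tetrahydropyran-4-one whose carbonyl carbon is C7 and whose α-carbon C8' already bears the C7' carbinol.
3. Cuts, in order: O–benzyl and O–silyl groups; C7–H (ketone reduction); C7–aryl (aryllithium on a Weinreb amide); ring bond C8–C8' (reverse Wolff ring contraction to an α-diazo pyranone); the diazo group; C7'–C8' (aldol).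
4. Forward: an aldol joins the first aryl unit to the six-membered ring, diazo transfer and photolysis contract it to the tetrahydrofuran, then come the second aryl unit, reduction and deprotection.
5. Stereochemistry: C7' and C8' from a D-proline anti aldol (C8' retained in the 1,2-shift), C8 by equilibration to the trans ester, C7 by Felkin–Anh hydride addition.

Key step: step 5

Remark: 1-benzyloxy-4-bromo-2-methoxybenzene is taken as a commercial building block, like tetrahydro-4H-pyran-4-one, O-benzylvanillin and D-proline.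

**Route**

Step 1
Reactants: 1 tetrahydro-4H-pyran-4-one; 2 4-benzyloxy-3-methoxybenzaldehyde (O-benzylvanillin)
Product: 3 (3R)-3-[(S)-(4-benzyloxy-3-methoxyphenyl)(hydroxy)methyl]tetrahydro-4H-pyran-4-one
Conditions: D-proline (30 mol %), 1 in excess (5 equiv), DMSO, H2O (3 equiv), rt
Reagents that add atoms: none
Why: Proline-catalysed direct aldol (enamine catalysis): the pyranone enamine, necessarily E, should add to the Si face of the aldehyde in a chair-like transition state organised by the carboxylic acid, so D-proline sets the anti (3R,1'S) pair, while excess ketone and a little water counter the low electrophilicity of the alkoxy-substituted aldehyde.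

Step 2
Reactants: 3 (3R)-3-[(S)-(4-benzyloxy-3-methoxyphenyl)(hydroxy)methyl]tetrahydro-4H-pyran-4-one
Product: 4 (3R)-3-[(S)-(4-benzyloxy-3-methoxyphenyl)(tert-butyldimethylsilyloxy)methyl]tetrahydro-4H-pyran-4-one
Conditions: TBSOTf, 2,6-lutidine, CH2Cl2, −78 → 0 °C
Reagents that add atoms: tert-butyldimethylsilyl trifluoromethanesulfonate, CC(C)(C)[Si](C)(C)OS(=O)(=O)C(F)(F)F
Why: O-Silylation of the secondary aldol hydroxyl with a silyl triflate and a hindered base is fast at low temperature, avoids retro-aldol and epimerisation, and blocks retro-aldol in the enolate chemistry that follows.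

Step 3
Reactants: 4 (3R)-3-[(S)-(4-benzyloxy-3-methoxyphenyl)(tert-butyldimethylsilyloxy)methyl]tetrahydro-4H-pyran-4-one
Product: 6 (3R)-3-[(S)-(4-benzyloxy-3-methoxyphenyl)(tert-butyldimethylsilyloxy)methyl]-5-(trifluoroacetyl)tetrahydro-4H-pyran-4-one, via lithium enolate 5 (not isolated)
Conditions: LiN(SiMe3)2, THF, −78 °C; then CF3CO2CH2CF3, −78 °C; cold dilute aq. HCl
Reagents that add atoms: 2,2,2-trifluoroethyl trifluoroacetate, O=C(OCC(F)(F)F)C(F)(F)F
Why: Kinetic deprotonation should take place at the unhindered α'-methylene C5 and not at the substituted methine C3, and Claisen-type C-trifluoroacetylation of that enolate gives the activated 1,3-dicarbonyl needed for diazo transfer.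

Step 4
Reactants: 6 (3R)-3-[(S)-(4-benzyloxy-3-methoxyphenyl)(tert-butyldimethylsilyloxy)methyl]-5-(trifluoroacetyl)tetrahydro-4H-pyran-4-one
Product: 7 (3R)-3-[(S)-(4-benzyloxy-3-methoxyphenyl)(tert-butyldimethylsilyloxy)methyl]-5-diazotetrahydro-4H-pyran-4-one
Conditions: MsN3, Et3N, H2O (1 equiv), MeCN, rt
Reagents that add atoms: methanesulfonyl azide, CS(=O)(=O)N=[N+]=[N-]
Why: Deacylative (detrifluoroacetylative) Regitz diazo transfer: the enolate of the trifluoroacetyl ketone adds to the sulfonyl azide and the adduct fragments, the trifluoroacetyl group leaving as its N-mesyl amide and the diazo group staying on C5 only.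

Step 5
Reactants: 7 (3R)-3-[(S)-(4-benzyloxy-3-methoxyphenyl)(tert-butyldimethylsilyloxy)methyl]-5-diazotetrahydro-4H-pyran-4-one
Product: 10 methyl (3R,4R)-4-[(S)-(4-benzyloxy-3-methoxyphenyl)(tert-butyldimethylsilyloxy)methyl]tetrahydrofuran-3-carboxylate, via ring-contracted ketene 8 (not isolated), via C3-epimeric ester mixture 9 (not isolated)
Conditions: hν (365 nm), degassed MeOH, rt; then NaOMe (0.2 equiv), MeOH, rt
Reagents that add atoms: methanol, CO
Why: Photochemical Wolff rearrangement: excitation of the s-cis-locked cyclic α-diazo ketone expels N2 while pyranone C3 (C8') shifts with its bonding pair from the carbonyl carbon C4 (future C7) to the diazo carbon C5 (future C8), giving ketene 8, which methanol captures as the ester. The closest known reaction type is the Wolff ring contraction of cyclic 2-diazo ketones, oxygen and nitrogen heterocycles included. The tetrahydrofuran ring arises by contraction of the six-membered ring through this 1,2-shift, which makes the C8–C8' bond; it is not a cyclisation of an open chain. C8' keeps its configuration because the migrating carbon moves with retention; the new centre C8 is first set by protonation of the ketene-derived enol, expected mainly from the face away from the C8' side chain (cis ester), and NaOMe then equilibrates it through the ester enolate to the trans ester, in which the ester avoids the bulky silyloxybenzyl group. The step needs rearrangement to outrun O–H insertion and 1,2-hydride shift of a free carbene, which the enforced s-cis geometry (concerted N2 loss and migration) and metal-free direct irradiation favour; only one carbon can migrate, and 365 nm light is not absorbed by the aryl ethers.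

Step 6
Reactants: 10 methyl (3R,4R)-4-[(S)-(4-benzyloxy-3-methoxyphenyl)(tert-butyldimethylsilyloxy)methyl]tetrahydrofuran-3-carboxylate
Product: 11 (3R,4R)-4-[(S)-(4-benzyloxy-3-methoxyphenyl)(tert-butyldimethylsilyloxy)methyl]-N-methoxy-N-methyltetrahydrofuran-3-carboxamide
Conditions: MeNH(OMe)·HCl, i-PrMgCl, THF, −20 → 0 °C; aq. NH4Cl
Reagents that add atoms: N,O-dimethylhydroxylamine hydrochloride, CNOC.Cl
Why: Aminolysis of the methyl ester by the chloromagnesium amide made in the flask (Weinreb amide synthesis) is standard for hindered esters, and any enolisation at C3 is harmless because the trans isomer is the thermodynamic one.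

Step 7
Reactants: 11 (3R,4R)-4-[(S)-(4-benzyloxy-3-methoxyphenyl)(tert-butyldimethylsilyloxy)methyl]-N-methoxy-N-methyltetrahydrofuran-3-carboxamide; 12 1-benzyloxy-4-bromo-2-methoxybenzene
Product: 14 (4-benzyloxy-3-methoxyphenyl){(3R,4R)-4-[(S)-(4-benzyloxy-3-methoxyphenyl)(tert-butyldimethylsilyloxy)methyl]tetrahydrofuran-3-yl}methanone, via aryllithium 13 (not isolated)
Conditions: 12, n-BuLi, THF, −78 °C; then 11, −78 → −40 °C; aq. NH4Cl
Reagents that add atoms: none
Why: Bromine–lithium exchange followed by Weinreb ketone synthesis: the chelated tetrahedral adduct persists until work-up, so the aryllithium should add once only and the trans ring centres are not disturbed.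

Step 8
Reactants: 14 (4-benzyloxy-3-methoxyphenyl){(3R,4R)-4-[(S)-(4-benzyloxy-3-methoxyphenyl)(tert-butyldimethylsilyloxy)methyl]tetrahydrofuran-3-yl}methanone
Product: 15 (S)-(4-benzyloxy-3-methoxyphenyl){(3R,4R)-4-[(S)-(4-benzyloxy-3-methoxyphenyl)(tert-butyldimethylsilyloxy)methyl]tetrahydrofuran-3-yl}methanol
Conditions: LiBH(s-Bu)3, THF, −78 °C; aq. NH4Cl
Reagents that add atoms: none
Why: Felkin–Anh reduction with a bulky hydride: with the ring bond C3–C4 (to the carbon carrying the silyloxybenzyl group) anti to the incoming hydride and the ring OCH2 carbon C2 beside the carbonyl oxygen, attack past C3–H should give the (S)-carbinol, and lithium bridging of the carbonyl and ring oxygens points to the same face.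

Step 9
Reactants: 15 (S)-(4-benzyloxy-3-methoxyphenyl){(3R,4R)-4-[(S)-(4-benzyloxy-3-methoxyphenyl)(tert-butyldimethylsilyloxy)methyl]tetrahydrofuran-3-yl}methanol
Product: 16 (S,S)-[(3R,4R)-tetrahydrofuran-3,4-diyl]bis[(4-benzyloxy-3-methoxyphenyl)methanol]
Conditions: Bu4NF, THF, 0 °C → rt; aq. NH4Cl
Reagents that add atoms: none
Why: Fluoride-driven Si–O cleavage (desilylation) frees the second benzylic alcohol while both phenols are still benzylated, so no phenoxide and hence no quinone methide can form under the basic conditions.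

Step 10
Reactants: 16 (S,S)-[(3R,4R)-tetrahydrofuran-3,4-diyl]bis[(4-benzyloxy-3-methoxyphenyl)methanol]
Product: 17 (S,S)-[(3R,4R)-tetrahydrofuran-3,4-diyl]bis[(4-hydroxy-3-methoxyphenyl)methanol], the target CNP0157038.3
Conditions: H2 (1 atm), Pd/C (10 wt %), EtOAc, rt
Reagents that add atoms: none
Why: Catalytic hydrogenolysis of the two aryl benzyl ethers under neutral conditions in a non-protic solvent should be much faster than C–O hydrogenolysis of the secondary benzylic alcohols, and no stereocentre is touched.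

**Compound list**

1 | tetrahydro-4H-pyran-4-one | O=C1CCOCC1 | starting material
2 | 4-benzyloxy-3-methoxybenzaldehyde (O-benzylvanillin) | COc1cc(C=O)ccc1OCc1ccccc1 | starting material
3 | (3R)-3-[(S)-(4-benzyloxy-3-methoxyphenyl)(hydroxy)methyl]tetrahydro-4H-pyran-4-one | O=C1CCOC[C@@H]1[C@H](O)c1ccc(OCc2ccccc2)c(OC)c1 | intermediate
4 | (3R)-3-[(S)-(4-benzyloxy-3-methoxyphenyl)(tert-butyldimethylsilyloxy)methyl]tetrahydro-4H-pyran-4-one | O=C1CCOC[C@@H]1[C@H](O[Si](C)(C)C(C)(C)C)c1ccc(OCc2ccccc2)c(OC)c1 | intermediate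
5 | lithium enolate of 4 (lithium 3,6-dihydro-2H-pyran-4-olate with C4=C5, side chain on C3; formed in the flask) | [Li]OC1=CCOC[C@@H]1[C@H](O[Si](C)(C)C(C)(C)C)c1ccc(OCc2ccccc2)c(OC)c1 | intermediate
6 | (3R)-3-[(S)-(4-benzyloxy-3-methoxyphenyl)(tert-butyldimethylsilyloxy)methyl]-5-(trifluoroacetyl)tetrahydro-4H-pyran-4-one (enolised 1,3-diketone, C5 undefined) | O=C1C(C(=O)C(F)(F)F)COC[C@@H]1[C@H](O[Si](C)(C)C(C)(C)C)c1ccc(OCc2ccccc2)c(OC)c1 | intermediate
7 | (3R)-3-[(S)-(4-benzyloxy-3-methoxyphenyl)(tert-butyldimethylsilyloxy)methyl]-5-diazotetrahydro-4H-pyran-4-one | O=C1C(=[N+]=[N-])COC[C@@H]1[C@H](O[Si](C)(C)C(C)(C)C)c1ccc(OCc2ccccc2)c(OC)c1 | intermediate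
8 | {(4R)-4-[(S)-(4-benzyloxy-3-methoxyphenyl)(tert-butyldimethylsilyloxy)methyl]dihydrofuran-3(2H)-ylidene}methanone (ring-contracted ketene; formed in the flask) | O=C=C1COC[C@@H]1[C@H](O[Si](C)(C)C(C)(C)C)c1ccc(OCc2ccccc2)c(OC)c1 | intermediate
9 | methyl (4R)-4-[(S)-(4-benzyloxy-3-methoxyphenyl)(tert-butyldimethylsilyloxy)methyl]tetrahydrofuran-3-carboxylate as the mixture of C3 epimers (formed in the flask) | COC(=O)C1COC[C@@H]1[C@H](O[Si](C)(C)C(C)(C)C)c1ccc(OCc2ccccc2)c(OC)c1 | intermediate
10 | methyl (3R,4R)-4-[(S)-(4-benzyloxy-3-methoxyphenyl)(tert-butyldimethylsilyloxy)methyl]tetrahydrofuran-3-carboxylate (trans) | COC(=O)[C@H]1COC[C@@H]1[C@H](O[Si](C)(C)C(C)(C)C)c1ccc(OCc2ccccc2)c(OC)c1 | intermediate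
11 | (3R,4R)-4-[(S)-(4-benzyloxy-3-methoxyphenyl)(tert-butyldimethylsilyloxy)methyl]-N-methoxy-N-methyltetrahydrofuran-3-carboxamide | CON(C)C(=O)[C@H]1COC[C@@H]1[C@H](O[Si](C)(C)C(C)(C)C)c1ccc(OCc2ccccc2)c(OC)c1 | intermediate
12 | 1-benzyloxy-4-bromo-2-methoxybenzene | COc1cc(Br)ccc1OCc1ccccc1 | starting material
13 | (4-benzyloxy-3-methoxyphenyl)lithium (formed in the flask) | [Li]c1ccc(OCc2ccccc2)c(OC)c1 | intermediate
14 | (4-benzyloxy-3-methoxyphenyl){(3R,4R)-4-[(S)-(4-benzyloxy-3-methoxyphenyl)(tert-butyldimethylsilyloxy)methyl]tetrahydrofuran-3-yl}methanone | COc1cc(C(=O)[C@H]2COC[C@@H]2[C@H](O[Si](C)(C)C(C)(C)C)c2ccc(OCc3ccccc3)c(OC)c2)ccc1OCc1ccccc1 | intermediate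
15 | (S)-(4-benzyloxy-3-methoxyphenyl){(3R,4R)-4-[(S)-(4-benzyloxy-3-methoxyphenyl)(tert-butyldimethylsilyloxy)methyl]tetrahydrofuran-3-yl}methanol | COc1cc([C@@H](O)[C@H]2COC[C@@H]2[C@H](O[Si](C)(C)C(C)(C)C)c2ccc(OCc3ccccc3)c(OC)c2)ccc1OCc1ccccc1 | intermediate
16 | (S,S)-[(3R,4R)-tetrahydrofuran-3,4-diyl]bis[(4-benzyloxy-3-methoxyphenyl)methanol] | COc1cc([C@@H](O)[C@H]2COC[C@@H]2[C@H](O)c2ccc(OCc3ccccc3)c(OC)c2)ccc1OCc1ccccc1 | intermediate
17 | (S,S)-[(3R,4R)-tetrahydrofuran-3,4-diyl]bis[(4-hydroxy-3-methoxyphenyl)methanol], (7S,8R,8'R,7'S) | COc1cc([C@@H](O)[C@H]2COC[C@@H]2[C@H](O)c2ccc(O)c(OC)c2)ccc1O | target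

**Count**

Total step count: 10. Longest linear sequence: 10 steps (1 → 17); aryl bromide 12 enters directly in step 7.

**Steps most likely to fail**

Step 1 (aldol). The alkoxy-substituted aldehyde is a weak electrophile, so enamine addition may be slow. Over long reaction times retro-aldol and dehydration to the enone may erode conversion and the anti selectivity. The fallback sets out from 1 and uses an electronically activated aldehyde whose phenol protection is exchanged afterwards. D-Proline aldol of 1 with commercial 4-formyl-2-methoxyphenyl acetate (vanillin acetate; the acyloxy group makes the aldehyde markedly more electrophilic) should give (3R)-3-[(S)-(4-acetoxy-3-methoxyphenyl)(hydroxy)methyl]tetrahydro-4H-pyran-4-one F1. Silylation with TBSOTf and 2,6-lutidine would give (3R)-3-[(S)-(4-acetoxy-3-methoxyphenyl)(tert-butyldimethylsilyloxy)methyl]tetrahydro-4H-pyran-4-one F2. Near-neutral methanolysis of the aryl acetate (NH4OAc, MeOH, rt) spares the base-sensitive β-silyloxy ketone and would give (3R)-3-[(S)-(tert-butyldimethylsilyloxy)(4-hydroxy-3-methoxyphenyl)methyl]tetrahydro-4H-pyran-4-one F3. Mitsunobu benzylation of the phenol (PhCH2OH, PPh3, diisopropyl azodicarboxylate, THF) comes back to the route at 4.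

Step 5 (Wolff ring contraction). If loss of N2 is not fully concerted with migration, the α-keto carbene may insert into the O–H bond of methanol or undergo 1,2-hydride shift from the neighbouring OCH2 group. Irradiation may also degrade the electron-rich arene, and equilibration to the trans ester may stall. The fallback sets out from 4 and contracts the ring without light or a free carbene, by the sulfonyl azide ring contraction of a silyl enol ether. Kinetic enolisation with in situ silylation (LiN(SiMe3)2, Me3SiCl, THF, −78 °C) should give tert-butyl{(S)-(4-benzyloxy-3-methoxyphenyl)[(3R)-4-(trimethylsilyloxy)-3,6-dihydro-2H-pyran-3-yl]methoxy}dimethylsilane F4. 4-Nitrobenzenesulfonyl azide in MeCN adds across the enol ether, and the triazoline loses N2 with the same 1,2-shift of the substituted ring carbon (retention). After aqueous work-up this would give (4R)-4-[(S)-(4-benzyloxy-3-methoxyphenyl)(tert-butyldimethylsilyloxy)methyl]-N-(4-nitrophenylsulfonyl)tetrahydrofuran-3-carboxamide F5 as C3 epimers. N-Methylation (MeI, K2CO3, DMF) activates the acyl sulfonamide as (4R)-4-[(S)-(4-benzyloxy-3-methoxyphenyl)(tert-butyldimethylsilyloxy)methyl]-N-methyl-N-(4-nitrophenylsulfonyl)tetrahydrofuran-3-carboxamide F6. NaOMe in MeOH then transfers the acyl group to methoxide and equilibrates C3, coming back to the route at 10.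

Step 8 (ketone reduction). Facial selectivity may be poor if the two ring carbons flanking C3 are not differentiated enough, or if chelated and non-chelated transition states compete, so that the (R)-carbinol forms alongside. The fallback sets out from 14 and replaces substrate control by reagent control. Corey–Bakshi–Shibata reduction with BH3·SMe2 and (R)-1-methyl-3,3-diphenyltetrahydro-1H,3H-pyrrolo[1,2-c][1,3,2]oxazaborole in THF at −20 °C treats the aryl group as the large substituent, as it does for aryl alkyl ketones, and should deliver the (S)-alcohol. It comes back to the route at 15 without any new compound.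

**Further compounds**

F1 | step 1 | (3R)-3-[(S)-(4-acetoxy-3-methoxyphenyl)(hydroxy)methyl]tetrahydro-4H-pyran-4-one | O=C1CCOC[C@@H]1[C@H](O)c1ccc(OC(C)=O)c(OC)c1
F2 | step 1 | (3R)-3-[(S)-(4-acetoxy-3-methoxyphenyl)(tert-butyldimethylsilyloxy)methyl]tetrahydro-4H-pyran-4-one | O=C1CCOC[C@@H]1[C@H](O[Si](C)(C)C(C)(C)C)c1ccc(OC(C)=O)c(OC)c1
F3 | step 1 | (3R)-3-[(S)-(tert-butyldimethylsilyloxy)(4-hydroxy-3-methoxyphenyl)methyl]tetrahydro-4H-pyran-4-one | O=C1CCOC[C@@H]1[C@H](O[Si](C)(C)C(C)(C)C)c1ccc(O)c(OC)c1
F4 | step 5 | tert-butyl{(S)-(4-benzyloxy-3-methoxyphenyl)[(3R)-4-(trimethylsilyloxy)-3,6-dihydro-2H-pyran-3-yl]methoxy}dimethylsilane | C[Si](C)(C)OC1=CCOC[C@@H]1[C@H](O[Si](C)(C)C(C)(C)C)c1ccc(OCc2ccccc2)c(OC)c1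
F5 | step 5 | (4R)-4-[(S)-(4-benzyloxy-3-methoxyphenyl)(tert-butyldimethylsilyloxy)methyl]-N-(4-nitrophenylsulfonyl)tetrahydrofuran-3-carboxamide (C3 epimers) | O=C(NS(=O)(=O)c1ccc(cc1)[N+](=O)[O-])C1COC[C@@H]1[C@H](O[Si](C)(C)C(C)(C)C)c1ccc(OCc2ccccc2)c(OC)c1
F6 | step 5 | (4R)-4-[(S)-(4-benzyloxy-3-methoxyphenyl)(tert-butyldimethylsilyloxy)methyl]-N-methyl-N-(4-nitrophenylsulfonyl)tetrahydrofuran-3-carboxamide (C3 epimers) | CN(C(=O)C1COC[C@@H]1[C@H](O[Si](C)(C)C(C)(C)C)c1ccc(OCc2ccccc2)c(OC)c1)S(=O)(=O)c1ccc(cc1)[N+](=O)[O-]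
F0 | step 8 | none | none
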